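**Retrosynthetic overview**
- The target comes from global desilylation of a protected hydroazulene, whose seven-membered ring is closed last by ring-closing metathesis at the tetrasubstituted C1=C10 alkene.
- The metathesis diene comes from a C5–C6 union: catalyst-controlled anti-allylboration of an aldehyde (fragment 2, already carrying the C7/C8 centres and the aryl ester) with a cyclopentenylmethyl boronate (fragment 1, carrying C4).
- Fragment 1 is made from 3-methylcyclopent-2-en-1-one (the five-membered ring is bought in) by CBS reduction, directed epoxidation, Wittig methylenation and borylative SN2′ epoxide opening.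
- Fragment 2 is made by an Evans syn-aldol of an isovaleryl imide with 3-methylbut-3-enal, reduction, and esterification with fragment 3 (silyl-protected 4-hydroxybenzoyl chloride).

Convention: positions are cited with guaiane numbering (C1=C10 alkene with CH3 on C10, C4 methyl carbinol, C5 ring-fusion CH, C6 CH–OH, C7 CH–iPr, C8 CH–O-ester, C9 CH2); both enantiomers of the CBS catalyst, 4-benzyl-2-oxazolidinone and TRIP are taken as commercially available.

**Fragment 1**

Step 1
Reactants: 1 3-methylcyclopent-2-en-1-one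
Product: 2 (1R)-3-methylcyclopent-2-en-1-ol
Conditions: BH3·SMe2 (0.6 equiv), (S)-2-methyl-CBS-oxazaborolidine (10 mol %), THF, −20 °C; MeOH quench
Reagents that add atoms: none
Why: Corey–Bakshi–Shibata reduction, in which the ketone binds the oxazaborolidine–borane complex with its alkenyl arm as the large group, so hydride reaches one carbonyl face only and the (R)-allylic alcohol is formed by 1,2-reduction.

Step 2
Reactants: 2 (1R)-3-methylcyclopent-2-en-1-ol
Product: 3 (1R,2R,5S)-5-methyl-6-oxabicyclo[3.1.0]hexan-2-ol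
Conditions: VO(acac)2 (2 mol %), tBuOOH (1.5 equiv, decane), CH2Cl2, 0 °C → rt
Reagents that add atoms: tert-butyl hydroperoxide, CC(C)(C)OO
Why: Hydroxyl-directed vanadium-catalysed epoxidation, in which the vanadate ester of the allylic alcohol delivers oxygen to the alkene face syn to the OH, so the carbinol centre sets the quaternary C–O centre that becomes C4 (S).

Step 3
Reactants: 3 (1R,2R,5S)-5-methyl-6-oxabicyclo[3.1.0]hexan-2-ol
Product: 4 (1S,5S)-5-methyl-6-oxabicyclo[3.1.0]hexan-2-one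
Conditions: Dess–Martin periodinane, pyridine, CH2Cl2, 0 °C → rt
Reagents that add atoms: none
Why: Dess–Martin oxidation of the secondary alcohol under buffered conditions leaves the epoxide and its two stereocentres untouched.

Step 4
Reactants: 4 (1S,5S)-5-methyl-6-oxabicyclo[3.1.0]hexan-2-one
Product: 5 (1S,5R)-1-methyl-4-methylidene-6-oxabicyclo[3.1.0]hexane
Conditions: Ph3PCH3Br, KOtBu, THF, 0 °C → rt
Reagents that add atoms: methyltriphenylphosphonium bromide, [Br-].C[P+](c1ccccc1)(c1ccccc1)c1ccccc1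
Why: Wittig methylenation, in which the non-stabilised ylide adds to the ketone while the epoxide is inert, gives the vinyl epoxide with the epoxide stereocentres unchanged.

Step 5
Reactants: 5 (1S,5R)-1-methyl-4-methylidene-6-oxabicyclo[3.1.0]hexane
Product: 6 (1S)-1-methyl-3-[(4,4,5,5-tetramethyl-1,3,2-dioxaborolan-2-yl)methyl]cyclopent-2-en-1-ol
Conditions: B2pin2 (1.1 equiv), CuCl (10 mol %), Xantphos (10 mol %), NaOtBu (20 mol %), MeOH (2 equiv), THF, rt
Reagents that add atoms: bis(pinacolato)diboron, CC1(C)OB(OC1(C)C)B1OC(C)(C)C(C)(C)O1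
Why: Copper-catalysed borylative SN2′ ring-opening of a vinyl epoxide, in which the copper boryl puts boron on the terminal CH2 and β-alkoxide elimination breaks only the allylic C–O bond, so the tertiary C–O bond keeps its configuration.

Step 6
Reactants: 6 (1S)-1-methyl-3-[(4,4,5,5-tetramethyl-1,3,2-dioxaborolan-2-yl)methyl]cyclopent-2-en-1-ol
Product: 7 triethyl({(1S)-1-methyl-3-[(4,4,5,5-tetramethyl-1,3,2-dioxaborolan-2-yl)methyl]cyclopent-2-en-1-yl}oxy)silane
Conditions: Et3SiOTf, 2,6-lutidine, CH2Cl2, −78 °C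
Reagents that add atoms: triethylsilyl trifluoromethanesulfonate, CC[Si](CC)(CC)OS(=O)(=O)C(F)(F)F
Why: Silyl ether protection of the tertiary alcohol with a silyl triflate and a hindered base is fast at low temperature and leaves the pinacol allylboronate alone.

**Fragment 3**

Step 7
Reactants: 8 4-hydroxybenzoic acid
Product: 10 4-[(tert-butyldimethylsilyl)oxy]benzoic acid, via bis-silyl compound 9 (not isolated)
Conditions: TBSCl (2.5 equiv), imidazole, DMF, rt; then AcOH/THF/H2O (3:1:1), rt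
Reagents that add atoms: tert-butyldimethylsilyl chloride, CC(C)(C)[Si](C)(C)Cl
Why: Silylation of both OH groups followed by selective hydrolysis of the labile silyl ester (protecting-group chemistry) leaves the acid-stable aryl silyl ether.

Step 8
Reactants: 10 4-[(tert-butyldimethylsilyl)oxy]benzoic acid
Product: 11 4-[(tert-butyldimethylsilyl)oxy]benzoyl chloride
Conditions: (COCl)2, DMF (cat.), CH2Cl2, 0 °C → rt; evaporated and used crude
Reagents that add atoms: oxalyl chloride, ClC(=O)C(=O)Cl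
Why: Acid chloride formation through the Vilsmeier-type chloroiminium activation is compatible with the aryl silyl ether.

**Fragment 2**

Step 9
Reactants: 12 (4R)-4-benzyl-1,3-oxazolidin-2-one; 13 3-methylbutanoyl chloride
Product: 14 (4R)-4-benzyl-3-(3-methylbutanoyl)-1,3-oxazolidin-2-one
Conditions: Et3N, DMAP (10 mol %), CH2Cl2, 0 °C → rt
Reagents that add atoms: none
Why: DMAP-catalysed N-acylation attaches the Evans auxiliary without touching its stereocentre.

Step 10
Reactants: 15 3-methylbut-3-en-1-ol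
Product: 16 3-methylbut-3-enal
Conditions: Dess–Martin periodinane, CH2Cl2, 0 °C; filtered cold and used at once as a solution
Reagents that add atoms: none
Why: Dess–Martin oxidation is neutral and fast, so the β,γ-unsaturated aldehyde is obtained without migration of the alkene into conjugation provided it is kept cold and used directly.

Step 11
Reactants: 14 (4R)-4-benzyl-3-(3-methylbutanoyl)-1,3-oxazolidin-2-one; 16 3-methylbut-3-enal
Product: 19 (4R)-4-benzyl-3-[(2R,3S)-3-hydroxy-5-methyl-2-(propan-2-yl)hex-5-enoyl]-1,3-oxazolidin-2-one, via boron Z-enolate 17 (not isolated), via boron aldolate 18 (not isolated)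
Conditions: Bu2BOTf (1.2 equiv), Et3N (1.4 equiv), CH2Cl2, 0 °C, 1 h; 16 (2 equiv), −78 → 0 °C; pH 7 buffer, MeOH, 30% H2O2, 0 °C
Reagents that add atoms: none
Why: Evans syn-aldol reaction, in which the Z-boron enolate reacts through a Zimmerman–Traxler chair on the face away from the benzyl group of the (R)-auxiliary, sets the isopropyl-bearing centre (2R, later C7) and the carbinol centre (3S, later C8) in the syn relationship.

Step 12
Reactants: 19 (4R)-4-benzyl-3-[(2R,3S)-3-hydroxy-5-methyl-2-(propan-2-yl)hex-5-enoyl]-1,3-oxazolidin-2-one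
Product: 20 (2S,3S)-5-methyl-2-(propan-2-yl)hex-5-ene-1,3-diol
Conditions: LiBH4 (2 equiv), MeOH (2 equiv), THF, 0 °C
Reagents that add atoms: none
Why: Reductive cleavage of the N-acyl oxazolidinone by hydride attack at the exocyclic carbonyl gives the 1,3-diol and returns the auxiliary, with no change at either stereocentre (the descriptor at C2 changes by priority only).

Step 13
Reactants: 20 (2S,3S)-5-methyl-2-(propan-2-yl)hex-5-ene-1,3-diol
Product: 21 (2S,3S)-5-methyl-2-(propan-2-yl)-1-[(triethylsilyl)oxy]hex-5-en-3-ol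
Conditions: Et3SiCl (1.05 equiv), imidazole, CH2Cl2, −40 → 0 °C
Reagents that add atoms: chlorotriethylsilane, CC[Si](Cl)(CC)CC
Why: Selective silylation of the primary alcohol over the hindered secondary one (steric differentiation in silyl ether protection).

Step 14
Reactants: 21 (2S,3S)-5-methyl-2-(propan-2-yl)-1-[(triethylsilyl)oxy]hex-5-en-3-ol; 11 4-[(tert-butyldimethylsilyl)oxy]benzoyl chloride
Product: 22 (2S,3S)-5-methyl-2-(propan-2-yl)-1-[(triethylsilyl)oxy]hex-5-en-3-yl 4-[(tert-butyldimethylsilyl)oxy]benzoate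
Conditions: Et3N, DMAP (0.3 equiv), CH2Cl2, 0 °C → rt
Reagents that add atoms: none
Why: DMAP-catalysed esterification of the secondary alcohol with the acid chloride proceeds at oxygen, so the carbinol configuration is retained.

Step 15
Reactants: 22 (2S,3S)-5-methyl-2-(propan-2-yl)-1-[(triethylsilyl)oxy]hex-5-en-3-yl 4-[(tert-butyldimethylsilyl)oxy]benzoate
Product: 23 (2S,3S)-1-hydroxy-5-methyl-2-(propan-2-yl)hex-5-en-3-yl 4-[(tert-butyldimethylsilyl)oxy]benzoate
Conditions: PPTS (0.2 equiv), MeOH/CH2Cl2, 0 °C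
Reagents that add atoms: none
Why: Acid-catalysed methanolysis (selective desilylation) cleaves the primary alkyl triethylsilyl ether far faster than the aryl TBS ether, and under this mild acid the ester does not migrate.

Step 16
Reactants: 23 (2S,3S)-1-hydroxy-5-methyl-2-(propan-2-yl)hex-5-en-3-yl 4-[(tert-butyldimethylsilyl)oxy]benzoate
Product: 24 (2R,3S)-5-methyl-1-oxo-2-(propan-2-yl)hex-5-en-3-yl 4-[(tert-butyldimethylsilyl)oxy]benzoate
Conditions: Dess–Martin periodinane, pyridine, CH2Cl2, 0 °C; used crude at once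
Reagents that add atoms: none
Why: Dess–Martin oxidation gives the α-branched β-acyloxy aldehyde without epimerisation or elimination (the α-descriptor changes from S to R by priority only).

**Union and ring closure**

Step 17
Reactants: 7 triethyl({(1S)-1-methyl-3-[(4,4,5,5-tetramethyl-1,3,2-dioxaborolan-2-yl)methyl]cyclopent-2-en-1-yl}oxy)silane; 24 (2R,3S)-5-methyl-1-oxo-2-(propan-2-yl)hex-5-en-3-yl 4-[(tert-butyldimethylsilyl)oxy]benzoate
Product: 26 (1R,2S,3S)-1-hydroxy-5-methyl-1-[(1S,2S)-2-methyl-5-methylidene-2-[(triethylsilyl)oxy]cyclopentyl]-2-(propan-2-yl)hex-5-en-3-yl 4-[(tert-butyldimethylsilyl)oxy]benzoate, via pinacol borate ester 25 (not isolated)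
Conditions: (S)-TRIP [(S)-3,3′-bis(2,4,6-triisopropylphenyl)-1,1′-binaphthyl-2,2′-diyl hydrogen phosphate] (10 mol %), 4 Å MS, toluene, −30 → 0 °C; aq NaHCO3 work-up
Reagents that add atoms: none
Why: Chiral-phosphoric-acid-catalysed allylboration through a closed Zimmerman–Traxler chair, in which the (S)-catalyst directs the boronate to the Si face of the aldehyde (6R), the ring-locked E geometry of the boronate (C4 trans to CH2B) places C4 equatorial so that C5/C6 come out anti (5S), the bond forms on the cyclopentene face anti to the C4 methyl where the silyloxy group presents only its oxygen, and allyl transposition leaves the exocyclic C1 methylene.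

Step 18
Reactants: 26 (1R,2S,3S)-1-hydroxy-5-methyl-1-[(1S,2S)-2-methyl-5-methylidene-2-[(triethylsilyl)oxy]cyclopentyl]-2-(propan-2-yl)hex-5-en-3-yl 4-[(tert-butyldimethylsilyl)oxy]benzoate
Product: 27 (3S,3aS,4R,5S,6S)-4-hydroxy-3,8-dimethyl-5-(propan-2-yl)-3-[(triethylsilyl)oxy]-1,2,3,3a,4,5,6,7-octahydroazulen-6-yl 4-[(tert-butyldimethylsilyl)oxy]benzoate
Conditions: second-generation Hoveyda–Grubbs catalyst RuCl2(H2IMes)(=CH-C6H4-2-OiPr) (15 mol % in three portions), toluene (2 mM), 100 °C, argon sparge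
Reagents that add atoms: none
Why: Ring-closing metathesis of the two 1,1-disubstituted alkenes, helped by the pre-formed five-membered ring, high dilution, heat and removal of ethene, closes the seven-membered ring as the tetrasubstituted C1=C10 alkene without touching any stereocentre.

Step 19
Reactants: 27 (3S,3aS,4R,5S,6S)-4-hydroxy-3,8-dimethyl-5-(propan-2-yl)-3-[(triethylsilyl)oxy]-1,2,3,3a,4,5,6,7-octahydroazulen-6-yl 4-[(tert-butyldimethylsilyl)oxy]benzoate
Product: 28 (3S,3aS,4R,5S,6S)-3,4-dihydroxy-3,8-dimethyl-5-(propan-2-yl)-1,2,3,3a,4,5,6,7-octahydroazulen-6-yl 4-hydroxybenzoate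
Conditions: Bu4NF (3 equiv), AcOH (3 equiv), THF, 0 °C → rt
Reagents that add atoms: none
Why: Fluoride-mediated desilylation buffered with acetic acid removes the aryl TBS and tertiary triethylsilyl groups while keeping the medium non-basic, so the C8 ester neither cleaves nor migrates to O6.

**Compound list**

1 | 3-methylcyclopent-2-en-1-one | CC1=CC(=O)CC1 | starting material
2 | (1R)-3-methylcyclopent-2-en-1-ol | CC1=C[C@H](O)CC1 | intermediate
3 | (1R,2R,5S)-5-methyl-6-oxabicyclo[3.1.0]hexan-2-ol | C[C@]12CC[C@@H](O)[C@H]1O2 | intermediate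
4 | (1S,5S)-5-methyl-6-oxabicyclo[3.1.0]hexan-2-one | C[C@]12CCC(=O)[C@H]1O2 | intermediate
5 | (1S,5R)-1-methyl-4-methylidene-6-oxabicyclo[3.1.0]hexane | C[C@]12CCC(=C)[C@H]1O2 | intermediate
6 | (1S)-1-methyl-3-[(4,4,5,5-tetramethyl-1,3,2-dioxaborolan-2-yl)methyl]cyclopent-2-en-1-ol | C[C@]1(O)CCC(CB2OC(C)(C)C(C)(C)O2)=C1 | intermediate
7 | triethyl({(1S)-1-methyl-3-[(4,4,5,5-tetramethyl-1,3,2-dioxaborolan-2-yl)methyl]cyclopent-2-en-1-yl}oxy)silane (fragment 1) | C[C@]1(O[Si](CC)(CC)CC)CCC(CB2OC(C)(C)C(C)(C)O2)=C1 | intermediate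
8 | 4-hydroxybenzoic acid | OC(=O)c1ccc(O)cc1 | starting material
9 | tert-butyldimethylsilyl 4-[(tert-butyldimethylsilyl)oxy]benzoate | CC(C)(C)[Si](C)(C)OC(=O)c1ccc(O[Si](C)(C)C(C)(C)C)cc1 | intermediate (not isolated)
10 | 4-[(tert-butyldimethylsilyl)oxy]benzoic acid | CC(C)(C)[Si](C)(C)Oc1ccc(C(=O)O)cc1 | intermediate
11 | 4-[(tert-butyldimethylsilyl)oxy]benzoyl chloride (fragment 3) | CC(C)(C)[Si](C)(C)Oc1ccc(C(=O)Cl)cc1 | intermediate
12 | (4R)-4-benzyl-1,3-oxazolidin-2-one | O=C1N[C@H](Cc2ccccc2)CO1 | starting material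
13 | 3-methylbutanoyl chloride | CC(C)CC(=O)Cl | starting material
14 | (4R)-4-benzyl-3-(3-methylbutanoyl)-1,3-oxazolidin-2-one | CC(C)CC(=O)N1[C@H](Cc2ccccc2)COC1=O | intermediate
15 | 3-methylbut-3-en-1-ol | C=C(C)CCO | starting material
16 | 3-methylbut-3-enal | C=C(C)CC=O | intermediate
17 | dibutylboron Z-enolate of 14 | CCCCB(CCCC)O/C(N1[C@H](Cc2ccccc2)COC1=O)=C\C(C)C | intermediate (not isolated)
18 | dibutylboron aldolate of 19 (O3–BBu2) | O=C(N1[C@H](Cc2ccccc2)COC1=O)[C@H](C(C)C)[C@@H](OB(CCCC)CCCC)CC(C)=C | intermediate (not isolated)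
19 | (4R)-4-benzyl-3-[(2R,3S)-3-hydroxy-5-methyl-2-(propan-2-yl)hex-5-enoyl]-1,3-oxazolidin-2-one | O=C(N1[C@H](Cc2ccccc2)COC1=O)[C@H](C(C)C)[C@@H](O)CC(C)=C | intermediate
20 | (2S,3S)-5-methyl-2-(propan-2-yl)hex-5-ene-1,3-diol | OC[C@H](C(C)C)[C@@H](O)CC(C)=C | intermediate
21 | (2S,3S)-5-methyl-2-(propan-2-yl)-1-[(triethylsilyl)oxy]hex-5-en-3-ol | CC[Si](CC)(CC)OC[C@H](C(C)C)[C@@H](O)CC(C)=C | intermediate
22 | (2S,3S)-5-methyl-2-(propan-2-yl)-1-[(triethylsilyl)oxy]hex-5-en-3-yl 4-[(tert-butyldimethylsilyl)oxy]benzoate | CC[Si](CC)(CC)OC[C@H](C(C)C)[C@@H](OC(=O)c1ccc(O[Si](C)(C)C(C)(C)C)cc1)CC(C)=C | intermediate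
23 | (2S,3S)-1-hydroxy-5-methyl-2-(propan-2-yl)hex-5-en-3-yl 4-[(tert-butyldimethylsilyl)oxy]benzoate | OC[C@H](C(C)C)[C@@H](OC(=O)c1ccc(O[Si](C)(C)C(C)(C)C)cc1)CC(C)=C | intermediate
24 | (2R,3S)-5-methyl-1-oxo-2-(propan-2-yl)hex-5-en-3-yl 4-[(tert-butyldimethylsilyl)oxy]benzoate (fragment 2) | O=C[C@H](C(C)C)[C@@H](OC(=O)c1ccc(O[Si](C)(C)C(C)(C)C)cc1)CC(C)=C | intermediate
25 | pinacol borate ester of 26 (O6–Bpin) | C=C1CC[C@](C)(O[Si](CC)(CC)CC)[C@@H]1[C@H](OB1OC(C)(C)C(C)(C)O1)[C@H](C(C)C)[C@@H](OC(=O)c1ccc(O[Si](C)(C)C(C)(C)C)cc1)CC(C)=C | intermediate (not isolated)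
26 | (1R,2S,3S)-1-hydroxy-5-methyl-1-[(1S,2S)-2-methyl-5-methylidene-2-[(triethylsilyl)oxy]cyclopentyl]-2-(propan-2-yl)hex-5-en-3-yl 4-[(tert-butyldimethylsilyl)oxy]benzoate | C=C1CC[C@](C)(O[Si](CC)(CC)CC)[C@@H]1[C@H](O)[C@H](C(C)C)[C@@H](OC(=O)c1ccc(O[Si](C)(C)C(C)(C)C)cc1)CC(C)=C | intermediate
27 | (3S,3aS,4R,5S,6S)-4-hydroxy-3,8-dimethyl-5-(propan-2-yl)-3-[(triethylsilyl)oxy]-1,2,3,3a,4,5,6,7-octahydroazulen-6-yl 4-[(tert-butyldimethylsilyl)oxy]benzoate | CC1=C2CC[C@](C)(O[Si](CC)(CC)CC)[C@@H]2[C@H](O)[C@H](C(C)C)[C@@H](OC(=O)c2ccc(O[Si](C)(C)C(C)(C)C)cc2)C1 | intermediate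
28 | (3S,3aS,4R,5S,6S)-3,4-dihydroxy-3,8-dimethyl-5-(propan-2-yl)-1,2,3,3a,4,5,6,7-octahydroazulen-6-yl 4-hydroxybenzoate | CC1=C2CC[C@](C)(O)[C@@H]2[C@H](O)[C@H](C(C)C)[C@@H](OC(=O)c2ccc(O)cc2)C1 | target

**Step count**
- Total: 19 steps (fragment 1: steps 1–6; fragment 3: steps 7–8; fragment 2: steps 9–16; union and endgame: steps 17–19).
- Longest linear sequence: 10 steps (9, 11, 12, 13, 14, 15, 16, 17, 18, 19), which is 10/19 of the total.

**Steps most likely to fail, with fallbacks**

Step 18 (metathesis to a tetrasubstituted alkene in a seven-membered ring). If 26 only oligomerises or stalls, the same C1=C10 bond is made by carbonyl coupling. The fallback sets out from 26: Et3SiOTf/2,6-lutidine gives the 6-O-triethylsilyl ether of 26 F3. Ozonolysis (O3, CH2Cl2/MeOH, −78 °C; Me2S) cleaves both methylidene groups to the cyclopentanone/methyl ketone diketone F4. Intramolecular McMurry coupling (TiCl3(DME)1.5, Zn–Cu couple, DME, reflux, syringe-pump addition) gives the 6-O-triethylsilyl ether of 27 F5. The step 19 conditions then remove all three silyl groups, so the route is rejoined at 28.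

Step 17 (allylboration of two hindered, chiral partners; three stereochemical elements must cooperate). If the catalysed reaction is too slow or gives the wrong face, the union is moved to an allylchromium reagent. The fallback sets out from 7: oxidation (NaBO3·4H2O, THF/H2O) gives [(3S)-3-methyl-3-(triethylsilyloxy)cyclopent-1-en-1-yl]methanol F1. CBr4/PPh3/2,6-lutidine (CH2Cl2, 0 °C) gives (3S)-1-(bromomethyl)-3-methyl-3-(triethylsilyloxy)cyclopent-1-ene F2. CrCl2 (4 equiv, THF, 0 °C) with aldehyde 24 then gives 26 by a Nozaki–Hiyama allylation. This goes through the same chair and so is anti at C5/C6, but the aldehyde face is now under Felkin–Anh control from the α-centre, which is not securely predictable here.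

Step 5 (copper boryl addition to a hindered 1,1-disubstituted alkene next to a quaternary epoxide carbon). If borylcupration fails, the epoxide is opened through a π-allyl palladium complex. The fallback sets out from 5: Pd(PPh3)4 (2 mol %) and AcOH in THF give [(3S)-3-hydroxy-3-methylcyclopent-1-en-1-yl]methyl acetate F6, with acetate attacking the unhindered CH2 terminus and the tertiary C–O bond untouched. Et3SiOTf/2,6-lutidine gives [(3S)-3-methyl-3-(triethylsilyloxy)cyclopent-1-en-1-yl]methyl acetate F7. Pd2(dba)3-catalysed borylation of the allylic acetate with B2pin2 (DMSO, 50 °C) returns to 7.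

**Further compounds**

F1 | step 17 | [(3S)-3-methyl-3-(triethylsilyloxy)cyclopent-1-en-1-yl]methanol | C[C@]1(O[Si](CC)(CC)CC)CCC(CO)=C1
F2 | step 17 | (3S)-1-(bromomethyl)-3-methyl-3-(triethylsilyloxy)cyclopent-1-ene | C[C@]1(O[Si](CC)(CC)CC)CCC(CBr)=C1
F3 | step 18 | 6-O-triethylsilyl ether of 26 | C=C1CC[C@](C)(O[Si](CC)(CC)CC)[C@@H]1[C@H](O[Si](CC)(CC)CC)[C@H](C(C)C)[C@@H](OC(=O)c1ccc(O[Si](C)(C)C(C)(C)C)cc1)CC(C)=C
F4 | step 18 | diketone from F3 (both =CH2 replaced by =O) | O=C1CC[C@](C)(O[Si](CC)(CC)CC)[C@@H]1[C@H](O[Si](CC)(CC)CC)[C@H](C(C)C)[C@@H](OC(=O)c1ccc(O[Si](C)(C)C(C)(C)C)cc1)CC(C)=O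
F5 | step 18 | 6-O-triethylsilyl ether of 27 | CC1=C2CC[C@](C)(O[Si](CC)(CC)CC)[C@@H]2[C@H](O[Si](CC)(CC)CC)[C@H](C(C)C)[C@@H](OC(=O)c2ccc(O[Si](C)(C)C(C)(C)C)cc2)C1
F6 | step 5 | [(3S)-3-hydroxy-3-methylcyclopent-1-en-1-yl]methyl acetate | C[C@]1(O)CCC(COC(C)=O)=C1
F7 | step 5 | [(3S)-3-methyl-3-(triethylsilyloxy)cyclopent-1-en-1-yl]methyl acetate | C[C@]1(O[Si](CC)(CC)CC)CCC(COC(C)=O)=C1
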